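## The problem

Sideritiflavone (15) is 5,3',4'-trihydroxy-6,7,8-trimethoxyflavone. It has no stereocentre, so the task is one of substitution pattern only. Ring A is a hexasubstituted benzene (C5 OH; C6, C7, C8 OMe; C8a O1; C4a C4): no position is free for a late aromatic substitution, and five oxygens must be placed on six adjacent carbons by construction. The four oxygens on C5 to C8 must be told apart, since only the one on C5, peri to the C4 carbonyl, is a free phenol. The usual plan builds ring C onto a preformed penta-oxygenated acetophenone, which needs a long run of oxidations and methylations and frees the 5-OH only by a selective demethylation at the end. The ring B catechol and the electron-rich ring A are easily oxidised, and the pyranone ring opens in strong base or hot acid, so the catechol stays masked to the last step and the late steps must be close to neutral. The feature that allows a shorter plan is the sequence C5–C6–C7–C8 of ring A: four contiguous oxygen-bearing carbons, the inner two both methoxylated, the outer two para to each other with one oxygen free and one methylated, closed by the C4a–C8a bond that ring A shares with the 4-pyranone ring C. This is the pattern that results when a cyclobutenone made from a squaric ester, carrying an alkenyl group on its carbinol carbon, opens to a dienylketene and recloses. The ketene carbonyl becomes the C5–OH next to C4a, the etherified carbinol carbon becomes C8, the two vinylic methoxy carbons become C6 and C7, and the alkene is the C5=C6 bond of a 2-aryl-4-pyranone in which rings B and C are already joined.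

## Retrosynthesis

**15 from 14.** The two benzyl C–O bonds of the catechol are cut last. Benzyl ethers should survive amide bases, a Grignard reagent, Ag2O/MeI and 138 °C, and they leave by neutral hydrogenolysis that touches neither the aryl methyl ethers nor the chelated 5-OH. Flavone 14 is the full skeleton with the ring A pattern already correct.

**14 from 11 (key cut).** The C4a–C5 bond of ring A is cut and the ring is folded back, through cyclohexadienone 13 and dienylketene 12, into cyclobutenone 11. The neighbouring cuts (a late C–O bond at C6 or C8, or the C4–C4a bond by acylation of a penta-oxygenated arene) all leave the hexasubstituted benzene as the problem; this cut dissolves it. Precursor 11 has no ring A at all: a four-membered ring and a monocyclic pyranone joined by one σ bond. The free OH at C5 and the three methyl ethers are told apart by the origin of the atoms, not by a selective reaction. The forward step asks that the methoxy group on the carbinol carbon rotates outward on ring opening and that the ketene closes onto C5 of the pyranone.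

**11 from 10, and 10 from 9 and 8.** The O–CH3 bond at the carbinol and then the C8–C8a bond (carbinol carbon to pyranone C6) are cut. This gives dimethyl squarate 8, which supplies C5 to C8 with all four oxygens, and the pyranonyl Grignard reagent 9. Joining through the pyranone carbon next to the carbonyl instead would need a β-alkoxyvinyl anion, which opens the ring by β-elimination, and would end in an air-sensitive 5,8-hydroquinone. Reagent 9 is an α-alkoxyvinyl metal without a β-leaving group, and the methylated carbinol oxygen ends as the 8-OMe.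

**9 from 7, and 7 from 5 through 6.** The C–Mg bond is traced to a C–I bond and this to the C6–H bond of pyranone 5. A lithium or magnesium amide, whose cation binds the pyranone carbonyl, would be expected to metalate next to the carbonyl. A zinc amide free of MgCl2 should take the most acidic proton, next to the ring oxygen, to give 6. Since 6 is too weak a nucleophile for 8, its position is stored as iodide 7 and released as 9 by exchange.

**5 from 2 and 3 through 4; 2 from 1.** The O1–C6 and C2–C3 bonds of the pyranone are cut (C-acylation, then addition–elimination). This leads to acid chloride 2, from commercial acid 1, and commercial (E)-4-methoxybut-3-en-2-one 3, with diketone 4 as the open-chain intermediate. Ring B enters with its protected catechol in place.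

## Roads not taken

Alternative 1: Cut O1–C2 and C2–C3 of ring C, the most obvious plan. Ring A arrives complete as 1-(2-hydroxy-3,4,5,6-tetramethoxyphenyl)ethan-1-one A1. It is O-aroylated with 2 and rearranged (Baker–Venkataraman) to the 1,3-diketone A2; cyclodehydration, cleavage of the chelated 5-methyl ether and debenzylation follow. A1 is itself a hexasubstituted benzene that must be made by successive oxygenation, methylation and acylation of a simpler phenol. The free 5-OH comes from a selective demethylation next to three other methyl ethers. The chosen plan never substitutes ring A and sets the OH/OMe pattern by mechanism.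

Alternative 2: Biomimetic order. Ring A enters at the phloroglucinol level of the polyketide pathway, as 3',4'-di-O-benzylluteolin A3 (from 2,4,6-trihydroxyacetophenone), and C6 and C8 are oxygenated afterwards, for example by dibromination to A4, copper-mediated methoxylation and selective 7-O-methylation. This needs two C–O bond formations on the finished flavone, a distinction between the 5- and 7-hydroxyls, and hot methoxide that can open the pyranone ring. It takes more steps for the same ring A.

Alternative 3: Three-component benzannulation of the Dötz type, with the same bonds as the chosen plan but C5 taken from carbon monoxide. The zerovalent chromium carbene complex A5, (OC)5Cr=C(OMe)(pyranonyl), made from 9, Cr(CO)6 and a methylating agent, would combine with dimethoxyacetylene A6 and one CO ligand to give 14. A6 is not a practical reagent: it must be made, is unstable and polymerises. The step also needs stoichiometric chromium. Squarate 8 is the stable, commercial equivalent of A6 plus two CO and needs only heat.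

Key step: step 6

## Route

Remark on the chemistry: the carbinol carbon of 10 and 11 and C4a of 13 are stereocentres formed racemic and destroyed within step 6, so no stereocontrol is needed. TMP = 2,2,6,6-tetramethylpiperidin-1-yl.

Step 1
Reactants: 1 3,4-bis(benzyloxy)benzoic acid
Product: 2 3,4-bis(benzyloxy)benzoyl chloride
Conditions: (COCl)2, cat. DMF, CH2Cl2, 0 °C to rt; evaporate
Reagents that add atoms: oxalyl chloride, ClC(=O)C(=O)Cl
Why: Standard acid chloride formation through the chloroiminium salt of DMF; the benzyl ethers are inert and the crude chloride is used directly.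

Step 2
Reactants: 2 3,4-bis(benzyloxy)benzoyl chloride; 3 (E)-4-methoxybut-3-en-2-one
Product: 5 2-[3,4-bis(benzyloxy)phenyl]-4H-pyran-4-one, via methoxyvinyl diketone 4 (not isolated)
Conditions: 3 (2.2 equiv), LiN(SiMe3)2 (2.2 equiv), THF, −78 °C; then 2, −78 °C; aq NH4Cl; then CF3CO2H (cat.), CH2Cl2, rt
Reagents that add atoms: none
Why: Claisen-type C-acylation of the kinetic methyl enolate of 3 (the second equivalent takes up the acidic diketone proton), then acid-catalysed 6-endo addition–elimination of the enol oxygen onto the β-methoxy enone with loss of methanol; this is a known one-flask 4-pyranone synthesis.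

Step 3
Reactants: 5 2-[3,4-bis(benzyloxy)phenyl]-4H-pyran-4-one
Product: 7 2-[3,4-bis(benzyloxy)phenyl]-6-iodo-4H-pyran-4-one, via pyranonylzinc chloride 6 (not isolated)
Conditions: TMPZnCl·LiCl (MgCl2-free, from lithium 2,2,6,6-tetramethylpiperidide and ZnCl2; 1.2 equiv), THF, 25 °C; then I2, THF, 0 °C; aq Na2S2O3
Reagents that add atoms: iodine, [I][I]
Why: C–H zincation with a hindered zinc amide, a reaction type known for chromones and 4-pyranones, should take the most acidic ring proton, the one next to the ring oxygen (C6), as long as no strong Lewis acid binds the carbonyl and steers the base to C3 or C5; the covalent C–Zn bond tolerates the pyranone carbonyl and iodinolysis fixes the site as a C–I bond.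

Step 4
Reactants: 7 2-[3,4-bis(benzyloxy)phenyl]-6-iodo-4H-pyran-4-one; 8 3,4-dimethoxycyclobut-3-ene-1,2-dione (dimethyl squarate)
Product: 10 rac-4-{6-[3,4-bis(benzyloxy)phenyl]-4-oxo-4H-pyran-2-yl}-4-hydroxy-2,3-dimethoxycyclobut-2-en-1-one, via pyranonylmagnesium chloride 9 (not isolated)
Conditions: iPrMgCl·LiCl (1.05 equiv), THF, −78 °C; then transfer into 8 (1.3 equiv), THF, −78 to −40 °C; aq NH4Cl at −40 °C
Reagents that add atoms: none
Why: Iodine–magnesium exchange on an acceptor-substituted alkenyl iodide is fast at −78 °C and gives an α-alkoxyvinyl Grignard reagent without a β-leaving group; 1,2-addition of alkenyl and heteroaryl organometallics to one carbonyl of 8 is the standard entry to 4-hydroxycyclobutenones, and the new carbinol centre is formed racemic.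

Step 5
Reactants: 10 rac-4-{6-[3,4-bis(benzyloxy)phenyl]-4-oxo-4H-pyran-2-yl}-4-hydroxy-2,3-dimethoxycyclobut-2-en-1-one
Product: 11 rac-4-{6-[3,4-bis(benzyloxy)phenyl]-4-oxo-4H-pyran-2-yl}-2,3,4-trimethoxycyclobut-2-en-1-one
Conditions: MeI (excess), Ag2O, CaSO4, MeCN, rt, dark
Reagents that add atoms: iodomethane, CI
Why: Silver-oxide-mediated (Purdie) O-methylation of the tertiary carbinol under nearly neutral conditions, as used for 4-hydroxycyclobutenones whose alkoxides tend to open the ring; the new methyl ether becomes the 8-OMe and blocks lactonisation of the ketene in step 6.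

Step 6
Reactants: 11 rac-4-{6-[3,4-bis(benzyloxy)phenyl]-4-oxo-4H-pyran-2-yl}-2,3,4-trimethoxycyclobut-2-en-1-one
Product: 14 2-[3,4-bis(benzyloxy)phenyl]-5-hydroxy-6,7,8-trimethoxy-4H-chromen-4-one, via dienylketene 12 (not isolated), via cyclohexadienone 13 (not isolated)
Conditions: p-xylene (degassed, 0.01 M), 138 °C, Ar
Reagents that add atoms: none
Why: Thermal conrotatory 4π opening of the cyclobutenone (cleavage of the carbonyl–carbinol C–C bond) should give dienylketene 12. The donor methoxy group on the carbinol carbon rotates outward, which places the pyranonyl group Z to the ketene as closure requires, and because the opening is reversible any E-ketene returns to 11 and is funnelled through the Z isomer. Ring A is then closed by a disrotatory 6π electrocyclisation of the ketene C=C, the C(OMe)=C(OMe) bond and the C5=C6 bond of the pyranone, which forms the C5–C4a bond of the flavone between the electrophilic ketene carbon and the nucleophilic carbon alpha to the pyranone carbonyl. Dienone 13 carries its only sp3 hydrogen at C4a between two carbonyl groups and should enolise at once to phenol 14, whose 5-OH is hydrogen-bonded to the C4 carbonyl. The closest known reaction type is the thermal ring expansion of squarate-derived 4-aryl-, 4-heteroaryl- and 4-alkenyl-4-alkoxycyclobutenones to hydroquinone monoethers, and the weakly aromatic pyranone C=C should behave more like an alkenyl than an aryl group. No stereocentre remains, since the carbinol centre of 11 becomes sp2 C8 and the transient C4a centre of 13 is lost on enolisation. The closure can reach only C5 of the pyranone, and the free OH at C5 with OMe at C6, C7 and C8 follows from the origin of the atoms (ketene oxygen, two vinylic methoxy groups, carbinol methyl ether). High dilution is chosen to keep the ketene from dimerising.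

Step 7
Reactants: 14 2-[3,4-bis(benzyloxy)phenyl]-5-hydroxy-6,7,8-trimethoxy-4H-chromen-4-one
Product: 15 sideritiflavone [2-(3,4-dihydroxyphenyl)-5-hydroxy-6,7,8-trimethoxy-4H-chromen-4-one]
Conditions: H2 (1 atm), 10% Pd/C, THF–MeOH, rt
Reagents that add atoms: none
Why: Hydrogenolysis of the two benzyl aryl ethers; the aryl methyl ethers, the chelated phenol and the flavone C2–C3 double bond should not be reduced under these mild conditions.

## Compound list

1 | 3,4-bis(benzyloxy)benzoic acid | OC(=O)c1ccc(OCc2ccccc2)c(OCc2ccccc2)c1 | starting material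
2 | 3,4-bis(benzyloxy)benzoyl chloride | ClC(=O)c1ccc(OCc2ccccc2)c(OCc2ccccc2)c1 | intermediate
3 | (E)-4-methoxybut-3-en-2-one | CO/C=C/C(C)=O | starting material
4 | (E)-1-[3,4-bis(benzyloxy)phenyl]-5-methoxypent-4-ene-1,3-dione | CO/C=C/C(=O)CC(=O)c1ccc(OCc2ccccc2)c(OCc2ccccc2)c1 | intermediate (not isolated)
5 | 2-[3,4-bis(benzyloxy)phenyl]-4H-pyran-4-one | O=c1ccoc(-c2ccc(OCc3ccccc3)c(OCc3ccccc3)c2)c1 | intermediate
6 | {6-[3,4-bis(benzyloxy)phenyl]-4-oxo-4H-pyran-2-yl}zinc chloride | O=c1cc(-c2ccc(OCc3ccccc3)c(OCc3ccccc3)c2)oc([Zn]Cl)c1 | intermediate (not isolated)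
7 | 2-[3,4-bis(benzyloxy)phenyl]-6-iodo-4H-pyran-4-one | O=c1cc(-c2ccc(OCc3ccccc3)c(OCc3ccccc3)c2)oc(I)c1 | intermediate
8 | 3,4-dimethoxycyclobut-3-ene-1,2-dione (dimethyl squarate) | COC1=C(OC)C(=O)C1=O | starting material
9 | {6-[3,4-bis(benzyloxy)phenyl]-4-oxo-4H-pyran-2-yl}magnesium chloride | O=c1cc(-c2ccc(OCc3ccccc3)c(OCc3ccccc3)c2)oc([Mg]Cl)c1 | intermediate (not isolated)
10 | rac-4-{6-[3,4-bis(benzyloxy)phenyl]-4-oxo-4H-pyran-2-yl}-4-hydroxy-2,3-dimethoxycyclobut-2-en-1-one | COC1=C(OC)C(O)(c2cc(=O)cc(-c3ccc(OCc4ccccc4)c(OCc4ccccc4)c3)o2)C1=O | intermediate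
11 | rac-4-{6-[3,4-bis(benzyloxy)phenyl]-4-oxo-4H-pyran-2-yl}-2,3,4-trimethoxycyclobut-2-en-1-one | COC1=C(OC)C(OC)(c2cc(=O)cc(-c3ccc(OCc4ccccc4)c(OCc4ccccc4)c3)o2)C1=O | intermediate
12 | (3Z)-4-{6-[3,4-bis(benzyloxy)phenyl]-4-oxo-4H-pyran-2-yl}-2,3,4-trimethoxybuta-1,3-dien-1-one | O=C=C(OC)/C(OC)=C(OC)\c1cc(=O)cc(-c2ccc(OCc3ccccc3)c(OCc3ccccc3)c2)o1 | intermediate (not isolated)
13 | rac-2-[3,4-bis(benzyloxy)phenyl]-6,7,8-trimethoxy-4aH-chromene-4,5-dione | COC1=C(OC)C(=O)C2C(=O)C=C(c3ccc(OCc4ccccc4)c(OCc4ccccc4)c3)OC2=C1OC | intermediate (not isolated)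
14 | 2-[3,4-bis(benzyloxy)phenyl]-5-hydroxy-6,7,8-trimethoxy-4H-chromen-4-one | COc1c(OC)c(O)c2c(=O)cc(-c3ccc(OCc4ccccc4)c(OCc4ccccc4)c3)oc2c1OC | intermediate
15 | sideritiflavone | COc1c(OC)c(O)c2c(=O)cc(-c3ccc(O)c(O)c3)oc2c1OC | target

## Step count and least certain steps

Total step count: 7. Longest linear sequence: 7 steps (1 to 15); 3 and 8 are bought and enter without prior steps.

**Step 6 (key step).** The most likely failure is a slow 6π closure onto the pyranone C5=C6 bond, which is partly delocalised and carries an acceptor. The ketene would then be lost by dimerisation or by capture with adventitious nucleophiles; return to 11 is harmless. The fallback sets out from 8 and returns at 15. It keeps the squarate ring synthesis but uses the simplest α-alkoxyvinyl partner and adds ring C afterwards in the classical way. 1-Methoxyvinyllithium (methyl vinyl ether, t-BuLi) is added to 8 to give 4-hydroxy-2,3-dimethoxy-4-(1-methoxyethenyl)cyclobut-2-en-1-one F1. Methylation as in step 5 gives 2,3,4-trimethoxy-4-(1-methoxyethenyl)cyclobut-2-en-1-one F2, and thermolysis in toluene gives 2,3,4,5-tetramethoxyphenol F3. C-acetylation at its only free position (Ac2O, BF3·OEt2, Fries type) gives 1-(2-hydroxy-3,4,5,6-tetramethoxyphenyl)ethan-1-one F4. Aldol condensation with commercial 3,4-bis(benzyloxy)benzaldehyde (KOH, EtOH) gives (E)-3-[3,4-bis(benzyloxy)phenyl]-1-(2-hydroxy-3,4,5,6-tetramethoxyphenyl)prop-2-en-1-one F5. I2 (cat.) in DMSO at 130 °C closes and dehydrogenates it to 2-[3,4-bis(benzyloxy)phenyl]-5,6,7,8-tetramethoxy-4H-chromen-4-one F6. BCl3 in CH2Cl2 then cleaves the chelated 5-methyl ether and both benzyl ethers and gives 15.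

**Step 4.** The iodide is a vinylogous acyl iodide, so the exchange reagent may attack C6 or the carbonyl instead of iodine. The Grignard reagent 9 may also add to unreacted 7 before it meets 8, or add to 8 in the conjugate sense with loss of methoxide. The fallback sets out from 2 and returns at 9. It builds the C6 handle into the ring synthesis and frees the carbanion by exchange at sulfur. Acylation of the lithium enolate of commercial 4,4-bis(methylsulfanyl)but-3-en-2-one with 2 gives 1-[3,4-bis(benzyloxy)phenyl]-5,5-bis(methylsulfanyl)pent-4-ene-1,3-dione F7. Acid-catalysed ring closure with loss of methanethiol gives 2-[3,4-bis(benzyloxy)phenyl]-6-(methylsulfanyl)-4H-pyran-4-one F8. mCPBA (1 equiv, −20 °C) gives 2-[3,4-bis(benzyloxy)phenyl]-6-(methanesulfinyl)-4H-pyran-4-one F9. Sulfoxide–magnesium exchange with iPrMgCl·LiCl at −78 °C gives 9, which is added to 8 as in step 4. This path also makes the C–H zincation of step 3, whose site selectivity is the other open question of the run-up, unnecessary.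

**Step 5.** Two things may go wrong: competing O-alkylation of the basic pyranone carbonyl to a methoxypyrylium salt, or ring opening and rearrangement of the tertiary cyclobutenol under the slightly basic conditions. The fallback sets out from 10 and returns at 14. It inverts the order of ring formation and methylation. Thermolysis of 10 under argon, as in step 6, gives the hydroquinone 2-[3,4-bis(benzyloxy)phenyl]-5,8-dihydroxy-6,7-dimethoxy-4H-chromen-4-one F10, whose 5-OH is deactivated by the hydrogen bond to the C4 carbonyl. Me2SO4 (1 equiv), K2CO3, acetone, under argon, should then methylate only the 8-OH and give 14.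

## Further compounds

F1 | step 6 | 4-hydroxy-2,3-dimethoxy-4-(1-methoxyethenyl)cyclobut-2-en-1-one | C=C(OC)C1(O)C(OC)=C(OC)C1=O
F2 | step 6 | 2,3,4-trimethoxy-4-(1-methoxyethenyl)cyclobut-2-en-1-one | C=C(OC)C1(OC)C(OC)=C(OC)C1=O
F3 | step 6 | 2,3,4,5-tetramethoxyphenol | COc1cc(O)c(OC)c(OC)c1OC
F4 | step 6 | 1-(2-hydroxy-3,4,5,6-tetramethoxyphenyl)ethan-1-one | CC(=O)c1c(O)c(OC)c(OC)c(OC)c1OC
F5 | step 6 | (E)-3-[3,4-bis(benzyloxy)phenyl]-1-(2-hydroxy-3,4,5,6-tetramethoxyphenyl)prop-2-en-1-one | O=C(/C=C/c1ccc(OCc2ccccc2)c(OCc2ccccc2)c1)c1c(O)c(OC)c(OC)c(OC)c1OC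
F6 | step 6 | 2-[3,4-bis(benzyloxy)phenyl]-5,6,7,8-tetramethoxy-4H-chromen-4-one | COc1c(OC)c(OC)c2c(=O)cc(-c3ccc(OCc4ccccc4)c(OCc4ccccc4)c3)oc2c1OC
F7 | step 4 | 1-[3,4-bis(benzyloxy)phenyl]-5,5-bis(methylsulfanyl)pent-4-ene-1,3-dione | CSC(SC)=CC(=O)CC(=O)c1ccc(OCc2ccccc2)c(OCc2ccccc2)c1
F8 | step 4 | 2-[3,4-bis(benzyloxy)phenyl]-6-(methylsulfanyl)-4H-pyran-4-one | CSc1cc(=O)cc(-c2ccc(OCc3ccccc3)c(OCc3ccccc3)c2)o1
F9 | step 4 | 2-[3,4-bis(benzyloxy)phenyl]-6-(methanesulfinyl)-4H-pyran-4-one | CS(=O)c1cc(=O)cc(-c2ccc(OCc3ccccc3)c(OCc3ccccc3)c2)o1
F10 | step 5 | 2-[3,4-bis(benzyloxy)phenyl]-5,8-dihydroxy-6,7-dimethoxy-4H-chromen-4-one | COc1c(OC)c(O)c2c(=O)cc(-c3ccc(OCc4ccccc4)c(OCc4ccccc4)c3)oc2c1O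
A1 | alternative 1 | 1-(2-hydroxy-3,4,5,6-tetramethoxyphenyl)ethan-1-one | CC(=O)c1c(O)c(OC)c(OC)c(OC)c1OC
A2 | alternative 1 | 1-[3,4-bis(benzyloxy)phenyl]-3-(2-hydroxy-3,4,5,6-tetramethoxyphenyl)propane-1,3-dione | O=C(CC(=O)c1ccc(OCc2ccccc2)c(OCc2ccccc2)c1)c1c(O)c(OC)c(OC)c(OC)c1OC
A3 | alternative 2 | 2-[3,4-bis(benzyloxy)phenyl]-5,7-dihydroxy-4H-chromen-4-one | O=c1cc(-c2ccc(OCc3ccccc3)c(OCc3ccccc3)c2)oc2cc(O)cc(O)c12
A4 | alternative 2 | 2-[3,4-bis(benzyloxy)phenyl]-6,8-dibromo-5,7-dihydroxy-4H-chromen-4-one | O=c1cc(-c2ccc(OCc3ccccc3)c(OCc3ccccc3)c2)oc2c(Br)c(O)c(Br)c(O)c12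
A5 | alternative 3 | pentacarbonyl[{6-[3,4-bis(benzyloxy)phenyl]-4-oxo-4H-pyran-2-yl}(methoxy)methylidene]chromium | COC(=[Cr](=C=O)(=C=O)(=C=O)(=C=O)=C=O)c1cc(=O)cc(-c2ccc(OCc3ccccc3)c(OCc3ccccc3)c2)o1
A6 | alternative 3 | dimethoxyacetylene | COC#COC
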